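**Early times.** At early times the two hands stand equal, so left-handed and right-handed product form in the ratio of their coupling constants, the selectivity factor s = 4.67. That ratio need not last, and the next run hangs on what it becomes: delta's charge of coupling partner or epsilon's.

| setting | delta | epsilon |
|---|---|---|
| left-handed substrate | 49 mM | 49 mM |
| coupling partner | 120 mM | 240 mM |
| right-handed substrate | 49 mM | 49 mM |
| time | 50 min | 50 min |

- which of these there is most of at the end, counted by the substrate in it, delta (left-handed product / left-handed substrate / right-handed product / right-handed substrate)
- which of these there is most of at the end, counted by the substrate in it, epsilon (left-handed product / left-handed substrate / right-handed product / right-handed substrate)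
- the largest of these amounts at the end, in percent of the left-handed substrate and right-handed substrate together charged, delta
- the largest of these amounts at the end, in percent of the left-handed substrate and right-handed substrate together charged, epsilon

    coupling partner + left-handed substrate → left-handed product (k1 = 0.0056 /M/s)
    2 coupling partner → self-condensation product (k2 = 3.4 × 10⁻⁴ /M/s)
    left-handed substrate ⇌ right-handed substrate (k3 = 2.2 × 10⁻⁴ /s)
    coupling partner ⇌ dormant form (K4 = 0.16, k4 = 2.9 × 10⁻⁴ /s)
    coupling partner + right-handed substrate → right-handed product (k5 = 0.0012 /M/s)

**One molecule.** Each substrate molecule stands at a fork: couple or invert. I write a and b for the pseudo-first-order coupling frequencies of left-handed and right-handed substrate (constant times coupling partner), and r = 0.0132 /min for inversion. With equal charges, balancing entries against exits for each hand gives residence times, left over right, of (b + 2r)/(a + 2r). Multiplying by a/b gives the fate ratio ρ, left-handed over right-handed product once the substrate is used, with the partner held at a fixed level. At delta's charge, a = 0.0403 /min and b = 0.00864 /min, so ρ = 2.45.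

**The decision.** At epsilon's charge ρ = 1.90, lower than delta's. The left-handed share of product therefore falls from 71.0 % to 65.5 %, while coupling runs twice as fast. I charge epsilon for a short run and delta for one that can stand longer. I name left-handed product as the top in both flasks as a judgement, not a reckoning, since ρ compares the two products and leaves out substrate still unused at 50 min. Since ρ is a fate, I give no yield at 50 min.

**The result.** The forecast gives left-handed product at 37 % in delta and left-handed product at 51 % in epsilon: “Doubling the coupling partner raises the yield by less than double”. The simulation gives left-handed product at 37.8 % in delta and left-handed product at 51.2 % in epsilon.

**What stands.** In epsilon at the end, the slowest mode has a half-life of 119 min, longer than the 50 min run, and the product ratio reads 2.77, above ρ at the charge, 1.90. With the partner at its end level of 44.9 % of charge, ρ gives 2.55.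

**A richer charge.** For epsilon's flask with 600 mM of coupling partner, ρ gives 1.42 at the charge and 1.93 at its end level of 38.7 %. That flask computes to 58.0 % left-handed and 30.8 % right-handed product, a ratio of 1.88.

The constants used here are made up, and the outcome is calculated.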